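**Retrosynthetic overview**
- Target ⇐ CBS reduction of an isopropenyl ketone ⇐ Ru-catalysed coupling of a ring ethynyl carbinol with an allylic alcohol, which builds the C(=CH2)CH2CH2C(=O) chain.
- Ring fragment (1S,3R,4R) ⇐ hydroxyl-tethered syn-chloro/anti-bromo addition to (S)-1-ethynyl-4-methylcyclohex-3-en-1-ol (the proposed new step).
- That cyclohexenol ⇐ cyclopropylcarbinyl → homoallyl ring expansion of a 5-ethynyl-2-methylbicyclo[3.1.0]hexan-2-ol; rear-side attack of water at the bridgehead sets C1.
- The bicyclo[3.1.0]hexane ⇐ intramolecular carbenoid cyclopropanation of an epoxide made from (S)-epichlorohydrin and dimetalated 2-methylbut-1-en-3-yne.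
- Ring order: the three- and five-membered rings form together first, then expand to the six-membered ring, the only ring of the target.

Assumption: the target is taken exactly as drawn, (1S,3R,4R) in the ring and (5R) in the side chain; common organometallics and halogen sources are treated as reagents.

**Route**

Step 1
Reactants: 1 2-methylbut-1-en-3-yne; 2 (S)-epichlorohydrin
Product: 3 (2S)-1-chloro-5-methylidenehept-6-yn-2-ol
Conditions: n-BuLi (2.1 equiv), KOt-Bu (2.1 equiv), THF–hexane, −78 → −20 °C; LiBr; then 2, −78 °C; aq NH4Cl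
Reagents that add atoms: none
Why: Lochmann–Schlosser dimetalation gives the acetylide/symmetrical 2-alkynylallyl dianion, whose allyl terminus opens the epoxide at its CH2 (SN2), so the stereocentre of 2 is untouched and stays (S).

Step 2
Reactants: 3 (2S)-1-chloro-5-methylidenehept-6-yn-2-ol
Product: 5 (1S,2S,5S)-5-ethynylbicyclo[3.1.0]hexan-2-ol, via epoxide 4 (not isolated)
Conditions: LTMP (3.5 equiv, from TMP + n-BuLi), t-BuOMe, −78 → 0 °C; aq NH4Cl
Reagents that add atoms: none
Why: Hodgson-type intramolecular cyclopropanation, in which LTMP closes the chlorohydrin to the epoxide and lithiates its CH2 trans to the chain; the lithium carbenoid adds to the 1,1-disubstituted alkene with rear-side loss of the epoxide oxygen, so the carbinol centre fixes C1 and C5 (cis-fused, OH trans to the cyclopropane CH2).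

Step 3
Reactants: 5 (1S,2S,5S)-5-ethynylbicyclo[3.1.0]hexan-2-ol
Product: 6 (1S,5S)-5-ethynylbicyclo[3.1.0]hexan-2-one
Conditions: Dess–Martin periodinane, CH2Cl2, 0 °C → rt
Reagents that add atoms: none
Why: Dess–Martin oxidation changes only the secondary carbinol, and C1 and C5 are not epimerisable.

Step 4
Reactants: 6 (1S,5S)-5-ethynylbicyclo[3.1.0]hexan-2-one
Product: 8 (1S)-1-ethynyl-4-methylcyclohex-3-en-1-ol, via tertiary cyclopropylcarbinol 7 (not isolated)
Conditions: MeMgBr (2.2 equiv; one equivalent is taken by the alkyne C–H), THF, −78 → 0 °C; then 1 M aq H2SO4, THF, 0 °C → rt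
Reagents that add atoms: methylmagnesium bromide, C[Mg]Br; water, O
Why: Grignard addition gives a sabinene-hydrate-type carbinol that ionises in dilute acid to the cyclopropylcarbinyl cation, and water opens the C1–C5 bond from the rear at the alkynyl-bearing bridgehead (cyclopropylcarbinyl → homoallyl ring expansion, as in sabinene hydrate → terpinen-4-ol), so that carbon becomes C1 of the cyclohexenol with inversion, (S).

Step 5
Reactants: 8 (1S)-1-ethynyl-4-methylcyclohex-3-en-1-ol
Product: 9 (1S,3R,4R)-3-bromo-4-chloro-1-ethynyl-4-methylcyclohexan-1-ol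
Conditions: NBS (1.05 equiv), ClTi(Oi-Pr)3 (1.2 equiv), CH2Cl2–hexane, −20 °C; then H2O
Reagents that add atoms: N-bromosuccinimide, O=C1CCC(=O)N1Br; chlorotitanium triisopropoxide, CC(C)O[Ti](Cl)(OC(C)C)OC(C)C
Why: Proposed new method: the tertiary alcohol exchanges onto Ti, NBS forms the bromonium reversibly on both faces, and only the bromonium anti to the O–Ti tether can be opened from inside, the Ti-bound chloride passing across a boat (C1 and C4 at the flagpoles) to the tertiary carbon, so Cl enters syn to O and Br ends anti (3R,4R), with the terminal alkyne inert to NBS; the closest known reaction is the Ti-alkoxide-directed bromochlorination of allylic alcohols (Burns), extended here to a transannular homoallylic tertiary alcohol.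

Step 6
Reactants: 10 methacrolein
Product: 11 2-methylpenta-1,4-dien-3-ol (racemic)
Conditions: CH2=CHMgBr, THF, −78 °C; aq NH4Cl
Reagents that add atoms: vinylmagnesium bromide, C=C[Mg]Br
Why: Grignard 1,2-addition to an enal; the carbinol centre is racemic and is erased in the next step.

Step 7
Reactants: 9 (1S,3R,4R)-3-bromo-4-chloro-1-ethynyl-4-methylcyclohexan-1-ol; 11 2-methylpenta-1,4-dien-3-ol (1.5 equiv)
Product: 12 6-[(1S,3R,4R)-3-bromo-4-chloro-1-hydroxy-4-methylcyclohexyl]-2-methylhepta-1,6-dien-3-one
Conditions: [CpRu(MeCN)3]PF6 (10 mol %), acetone, rt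
Reagents that add atoms: none
Why: Trost ruthenium-catalysed alkyne–alkene coupling through a ruthenacycle, in which the quaternary propargylic carbinol directs the new C–C bond to the internal alkyne carbon (branched 1,1-disubstituted alkene) and only the monosubstituted vinyl group of the dienol reacts, the enol formed tautomerising to the ketone; no ring stereocentre is touched.

Step 8
Reactants: 12 6-[(1S,3R,4R)-3-bromo-4-chloro-1-hydroxy-4-methylcyclohexyl]-2-methylhepta-1,6-dien-3-one
Product: 13 (1S,3R,4R)-3-bromo-4-chloro-1-[(5R)-5-hydroxy-6-methylhepta-1,6-dien-2-yl]-4-methylcyclohexan-1-ol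
Conditions: (S)-Me-CBS (20 mol %), catecholborane (1.8 equiv), toluene, −78 °C; then H2O
Reagents that add atoms: none
Why: Corey–Bakshi–Shibata 1,2-reduction under reagent control, with the isopropenyl group as the large substituent, so the (S)-catalyst gives the (R)-allylic alcohol; the halides, alkenes and tertiary alcohol are inert at −78 °C.

**Compound list**
1 | 2-methylbut-1-en-3-yne | C=C(C)C#C | starting material
2 | (S)-epichlorohydrin, (2S)-2-(chloromethyl)oxirane | ClC[C@@H]1CO1 | starting material
3 | (2S)-1-chloro-5-methylidenehept-6-yn-2-ol | C#CC(=C)CC[C@H](O)CCl | intermediate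
4 | (2S)-2-(3-methylidenepent-4-yn-1-yl)oxirane | C#CC(=C)CC[C@H]1CO1 | intermediate
5 | (1S,2S,5S)-5-ethynylbicyclo[3.1.0]hexan-2-ol | O[C@H]1CC[C@]2(C#C)C[C@H]12 | intermediate
6 | (1S,5S)-5-ethynylbicyclo[3.1.0]hexan-2-one | O=C1CC[C@]2(C#C)C[C@H]12 | intermediate
7 | (1S,2R,5S)-5-ethynyl-2-methylbicyclo[3.1.0]hexan-2-ol (major C2 epimer; C2 is lost on ionisation) | C[C@@]1(O)CC[C@]2(C#C)C[C@H]12 | intermediate
8 | (1S)-1-ethynyl-4-methylcyclohex-3-en-1-ol | C#C[C@]1(O)CCC(C)=CC1 | intermediate
9 | (1S,3R,4R)-3-bromo-4-chloro-1-ethynyl-4-methylcyclohexan-1-ol | C#C[C@]1(O)CC[C@@](C)(Cl)[C@H](Br)C1 | intermediate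
10 | methacrolein (2-methylprop-2-enal) | C=C(C)C=O | starting material
11 | 2-methylpenta-1,4-dien-3-ol (racemic) | C=CC(O)C(C)=C | intermediate
12 | 6-[(1S,3R,4R)-3-bromo-4-chloro-1-hydroxy-4-methylcyclohexyl]-2-methylhepta-1,6-dien-3-one | C=C(C)C(=O)CCC(=C)[C@]1(O)CC[C@@](C)(Cl)[C@H](Br)C1 | intermediate
13 | (1S,3R,4R)-3-bromo-4-chloro-1-[(5R)-5-hydroxy-6-methylhepta-1,6-dien-2-yl]-4-methylcyclohexan-1-ol | C=C(C)[C@H](O)CCC(=C)[C@]1(O)CC[C@@](C)(Cl)[C@H](Br)C1 | target

**Totals**
Total steps: 8. Longest linear sequence: 7 (steps 1, 2, 3, 4, 5, 7, 8).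

**Steps most likely to fail, with fallbacks**

Step 5 (the proposed new step). The tethered chloride must beat two competitors: attack of the oxygen itself on the bromonium, and untethered chloride, which would favour the other diastereomer. The fallback sets out from 8 and comes back at 9. NBS alone in CH2Cl2 at 0 °C gives the transannular bromo ether (1R,2R,4S)-2-bromo-4-ethynyl-1-methyl-7-oxabicyclo[2.2.1]heptane F1; this is bromoetherification as known for terpinen-4-ol-type alcohols, with oxygen attacking the tertiary carbon anti to bromine. Dry HCl in CH2Cl2 at −40 °C then cleaves the tertiary C(Me)–O bond, the classical hydrogen halide opening of 1,4-cineole-type ethers. The anti bromine bridges the cation, so chloride enters on the face the oxygen leaves, and the alkynyl-substituted C–O bond, which ionises far less readily, is kept; the product is 9.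

Step 2. The lithium carbenoid has to cyclopropanate a conjugated enyne that carries a lithium acetylide. The fallback sets out from 1 and comes back at 6. The dianion of 1 is alkylated with ethylene oxide to 4-methylidenehex-5-yn-1-ol F2, and Jones oxidation gives 4-methylidenehex-5-ynoic acid F3. Oxalyl chloride gives 4-methylidenehex-5-ynoyl chloride F4, and diazomethane gives 1-diazo-5-methylidenehept-6-yn-2-one F5. Copper(I)/chiral bis(oxazoline)-catalysed intramolecular cyclopropanation, known for 1-diazohex-5-en-2-ones, then gives 6 directly, with the catalyst enantiomer chosen for (1S,5S).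

Step 4. If the homoallyl cation becomes free before water arrives, the ee at C1 erodes; elimination and over-hydration are further risks. The fallback sets out from 6 and comes back at 8. Aqueous HClO4 in acetone opens the cyclopropyl ketone by homo-conjugate addition of water at the alkynyl-bearing carbon, still a ring expansion, to achiral 4-ethynyl-4-hydroxycyclohexan-1-one F6. Enantioselective deprotonation with a lithium bis(1-phenylethyl)amide (excess, LiCl) and trapping with PhNTf2 gives (4S)-4-ethynyl-4-hydroxycyclohex-1-en-1-yl trifluoromethanesulfonate F7, the base enantiomer being chosen by experiment. Me2CuLi replaces the triflate by methyl to give 8.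

**Further compounds**
F1 | step 5 | (1R,2R,4S)-2-bromo-4-ethynyl-1-methyl-7-oxabicyclo[2.2.1]heptane | C#C[C@@]12CC[C@@](C)(O1)[C@H](Br)C2
F2 | step 2 | 4-methylidenehex-5-yn-1-ol | C#CC(=C)CCCO
F3 | step 2 | 4-methylidenehex-5-ynoic acid | C#CC(=C)CCC(=O)O
F4 | step 2 | 4-methylidenehex-5-ynoyl chloride | C#CC(=C)CCC(=O)Cl
F5 | step 2 | 1-diazo-5-methylidenehept-6-yn-2-one | C#CC(=C)CCC(=O)C=[N+]=[N-]
F6 | step 4 | 4-ethynyl-4-hydroxycyclohexan-1-one | C#CC1(O)CCC(=O)CC1
F7 | step 4 | (4S)-4-ethynyl-4-hydroxycyclohex-1-en-1-yl trifluoromethanesulfonate | C#C[C@]1(O)CCC(OS(=O)(=O)C(F)(F)F)=CC1
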